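The data were generated by integration from invented constants.

Dawn and spring run alike until 80 min, and what parts them afterwards is whether intermediate is then being made faster or slower than it is used up.

| flask | substrate | coupling partner | temperature | remark | time |
|---|---|---|---|---|---|
| maple | 0.20 M | 1.3 equiv | 100 °C | run made earlier |  |
| dawn | 0.10 M | 1.30 equiv |  | at 100 °C throughout | 6.0 h |
| spring | 0.10 M | 1.30 equiv |  | at 100 °C until 80 min, from then on at 60 °C | 6.0 h |

maple run (percent of the substrate charged)

| time / min | intermediate / % | product / % |
|---|---|---|
| 8.00 | 15.3 | 0.8 |
| 15.0 | 24.7 | 1.3 |
| 30.0 | 36.7 | 3.8 |
| 60.0 | 48.4 | 12.4 |
| 120 | 47.6 | 29.6 |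

(readings scatter by 0.5 percentage points)

- the winner by amount of intermediate, in percent of the substrate charged; "neither" if no more than 2 percentage points parts them (dawn / spring / neither)
- how much intermediate is there at the end, in percent of the substrate charged: dawn
- how much intermediate is there at the end, in percent of the substrate charged: spring

From the maple run we read a second-order constant of 0.00142 M⁻¹ s⁻¹ for substrate meeting coupling partner, and a first-order constant of 0.00597 min⁻¹ for intermediate going to product. Their quotient, 14.2 M⁻¹, we call the balance constant: multiplied by substrate and coupling partner and divided by intermediate, all in molar, it gives making over using.

Dawn, left hot, should reach 6.0 h with 13.3 % of its substrate, the limiting reagent, and 0.0433 M of coupling partner. Setting making equal to using gives a first answer of 8.20 % intermediate, but that supposes intermediate keeps up with a falling making, so we go round through the run instead. At 80 min both flasks should hold 50.5 % substrate and about 37.7 % intermediate. We then take two blocks of 140 min for dawn, each keeping the first-order survivors of the intermediate already there and adding the substrate used in that block, decayed over half the block. With 23.5 % substrate between the blocks, the first block gives 34.1 % intermediate and the second 21.5 %. Put back into the balance constant, this second answer makes making over using 0.381 at the end of dawn, so the first answer was too low.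

Spring at its change should hold more intermediate than dawn's end, with the ratio at 1.53, still above one. What 60 °C does to each step is our guess, but we expect spring to stay near that figure, so leave it cold.

The forecast gives spring, with 22 % for dawn and 39 % for spring, reckoning that cooling “slows both steps roughly twentyfold”.

The flasks give 20.8 % for dawn and 42.2 % for spring, so spring wins, and spring still holds 45.2 % of its substrate at the end.

    substrate + coupling partner → intermediate + released group (k = 0.00140 M⁻¹ s⁻¹, Ea = 71.0 kJ mol⁻¹)
    intermediate → product (k = 1.00 × 10⁻⁴ s⁻¹, Ea = 118 kJ mol⁻¹)
    (constants at 100 °C)

Dawn's end state, put into the balance constant, gives making over using of 0.402, below one. A neighbour of dawn charged with 0.330 equiv of coupling partner ends with 7.66 % intermediate, and the same constant puts its making over using at 0.397.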